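**Retrosynthetic overview**
- The four O-methyl groups are removed last. Before that, the 17-membered macrocycle is opened at the ring B–O–ring A diaryl ether, which is closed late by palladium-catalysed C–O coupling at an unhindered aryl chloride.
- The strategy rests on ring C: it carries four contiguous substituents (CH2CH2 chain at C1, O–ring D at C2, oxygens at C3 and C4), and its C2–O bond to ring D is flanked on both sides. That C–O bond is therefore made first on an sp carbon, and ring C is grown around it.
- Ring C is built by Danheiser benzannulation of aryl ynol ether 13 with 2,3-dimethoxycyclobut-2-enone 17 (bonds C6–C1 and C2–C3, then C5–C6). The extra C6 hydroxyl is removed through its triflate.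
- Ynol ether 13 comes from the ring D–ring A bibenzyl phenol 6 (Wittig, hydrogenation), trichloroethylene and triflate 10. Cyclobutenone 17 comes from dimethyl squarate by hydride addition, acetylation and SmI2 removal of the acetoxy group.
- Ring order: rings A, B and D are bought, ring C is formed in step 10, the macrocycle in step 14.

Key step: step 10

Remark: the target has no stereocentre (15, 16 and 19 are racemic and lose their stereocentres later). Ring C is numbered C1 (chain to ring B), C2 (O to ring D), C3 and C4 (OH), C5 and C6 (H). Compounds 1, 3, 7, 9 and 14 are taken as commercial.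

**Step 1**
Reactants: 1 3-hydroxy-4,5-dimethoxybenzaldehyde
Product: 2 3,4-dimethoxy-5-(methoxymethoxy)benzaldehyde
Conditions: MOMCl, i-Pr2NEt, CH2Cl2, 0 °C → rt
Reagents that add atoms: chloromethyl methyl ether, COCCl
Why: O-alkylation of the phenol protects the oxygen that later forms the ring A–ring B ether as a MOM acetal, which tolerates the base, organolithium, heat and palladium–formate conditions ahead.

**Step 2**
Reactants: 3 (2-hydroxybenzyl)triphenylphosphonium bromide; 2 3,4-dimethoxy-5-(methoxymethoxy)benzaldehyde
Product: 5 2-[2-(3,4-dimethoxy-5-(methoxymethoxy)phenyl)ethenyl]phenol (E/Z mixture), via phosphonium ylide phenoxide 4 (not isolated)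
Conditions: KOtBu (2.2 equiv), THF, 0 °C; then 2, 0 → 60 °C; AcOH quench
Reagents that add atoms: none
Why: Wittig olefination, in which two equivalents of base give the phenoxide ylide that condenses with aldehyde 2 to form the carbon bridge between rings D and A; the alkene geometry is irrelevant because it is hydrogenated next.

**Step 3**
Reactants: 5 2-[2-(3,4-dimethoxy-5-(methoxymethoxy)phenyl)ethenyl]phenol
Product: 6 2-[2-(3,4-dimethoxy-5-(methoxymethoxy)phenyl)ethyl]phenol
Conditions: H2 (1 atm), Pd/C (palladium on carbon), EtOAc, rt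
Reagents that add atoms: none
Why: Heterogeneous catalytic hydrogenation saturates the stilbene double bond; no benzyl ether or halide is present, and the MOM acetal and methyl ethers are inert.

**Step 4**
Reactants: 6 2-[2-(3,4-dimethoxy-5-(methoxymethoxy)phenyl)ethyl]phenol; 7 trichloroethylene
Product: 8 (E)-1,2-dichlorovinyl ether of phenol 6
Conditions: 7 (excess), K2CO3, DMF, 70 °C
Reagents that add atoms: none
Why: Base-mediated addition of the phenoxide to dichloroacetylene formed in situ from trichloroethylene (net addition–elimination) gives the (E)-dichlorovinyl aryl ether, so the crowded C2–O bond of ring C is made here on an unhindered two-carbon unit.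

**Step 5**
Reactants: 9 2-(4-chlorophenyl)ethanol
Product: 10 2-(4-chlorophenyl)ethyl trifluoromethanesulfonate
Conditions: Tf2O, pyridine, CH2Cl2, −78 → −20 °C; used at once
Reagents that add atoms: trifluoromethanesulfonic anhydride, O=S(=O)(OS(=O)(=O)C(F)(F)F)C(F)(F)F
Why: O-sulfonylation of the primary alcohol gives an electrophile reactive enough to alkylate an alkynyllithium at low temperature without a polar cosolvent.

**Step 6**
Reactants: 8 (E)-1,2-dichlorovinyl ether of phenol 6; 10 2-(4-chlorophenyl)ethyl trifluoromethanesulfonate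
Product: 13 1-{[4-(4-chlorophenyl)but-1-yn-1-yl]oxy}-2-[2-(3,4-dimethoxy-5-(methoxymethoxy)phenyl)ethyl]benzene, via chloroalkynyl ether 11 (not isolated), via lithium aryloxyacetylide 12 (not isolated)
Conditions: n-BuLi (2.1 equiv), THF, −78 → −40 °C; then 10, −78 → 0 °C; Et3N-deactivated silica
Reagents that add atoms: none
Why: Dichlorovinyl ether route to ynol ethers, in which n-BuLi eliminates HCl and then exchanges the alkynyl chloride for lithium, and the lithium acetylide is C-alkylated by the primary triflate in an SN2 reaction at low temperature, where E2 elimination to the styrene is slow.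

**Step 7**
Reactants: 14 dimethyl squarate
Product: 15 4-hydroxy-2,3-dimethoxycyclobut-2-en-1-one (racemic)
Conditions: LiAlH(OtBu)3 (1.05 equiv), THF, −78 °C; pH 7 buffer work-up
Reagents that add atoms: none
Why: 1,2-Addition of the hindered aluminium hydride to one squarate carbonyl at low temperature stops at the 4-hydroxycyclobutenone, since the remaining carbonyl is a deactivated vinylogous ester.

**Step 8**
Reactants: 15 4-hydroxy-2,3-dimethoxycyclobut-2-en-1-one
Product: 16 4-acetoxy-2,3-dimethoxycyclobut-2-en-1-one (racemic)
Conditions: Ac2O, pyridine, DMAP (cat.), CH2Cl2, 0 °C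
Reagents that add atoms: acetic anhydride, CC(=O)OC(C)=O
Why: Acylation under buffered basic conditions turns the hydroxyl into an α-acyloxy leaving group without the acid that would rearrange 15 to methyl semisquarate.

**Step 9**
Reactants: 16 4-acetoxy-2,3-dimethoxycyclobut-2-en-1-one
Product: 17 2,3-dimethoxycyclobut-2-en-1-one
Conditions: SmI2 (2.2 equiv), THF–MeOH, −78 °C
Reagents that add atoms: none
Why: Samarium diiodide reduction of an α-acyloxy ketone (electron transfer to the carbonyl, loss of acetate, protonation by methanol) replaces C–OAc by C–H, and the methoxy-bearing terminus of the intermediate is the poorer carbanion site, which should favour protonation at the former acetoxy carbon.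

**Step 10**
Reactants: 13 ynol ether; 17 2,3-dimethoxycyclobut-2-en-1-one
Product: 22 2-[2-(4-chlorophenyl)ethyl]-4,5-dimethoxy-3-{2-[2-(3,4-dimethoxy-5-(methoxymethoxy)phenyl)ethyl]phenoxy}phenol, via dimethoxyvinylketene 18 (not isolated), via vinylcyclobutenone adduct 19 (not isolated), via dienylketene 20 (not isolated), via cyclohexadienone 21 (not isolated)
Conditions: 17 (2–3 equiv, in portions), toluene, 80 → 110 °C, sealed tube; then KOH, MeOH, rt
Reagents that add atoms: none
Why: Heating opens 17 in a four-electron electrocyclic step to vinylketene 18, whose ketene C=C adds [2+2] to the alkyne of 13 to give 4-vinylcyclobutenone 19 (bonds C6–C1 and C2–C3); a second four-electron opening gives dienylketene 20, which closes and tautomerises through 21 to phenol 22 (Danheiser benzannulation). The closest known cases are benzannulations of cyclobutenones with alkoxy- and siloxyalkynes, which place the alkyne oxygen meta to the new hydroxyl as here; the combination of a 2,3-dialkoxycyclobutenone with an aryl alkynyl ether has not been tried, so the risk of the route sits in this pairing. Ring C is closed by disrotatory six-electron electrocyclisation of the dienylketene (bond C5–C6), followed by enolisation. No stereocentre results: the quaternary carbon of 19 is lost on ring opening, and outward rotation of its methoxy group places the vinyl group cis to the ketene, as the closure needs. The step needs a single alkyne orientation, which the polarised ynol ether secures: its chain-bearing carbon is the nucleophilic one and bonds to the ketene carbonyl carbon, so the aryloxy carbon ends next to the methoxy-bearing carbon (C2 next to C3). The aryloxy group has no hydrogen β to oxygen, so the retro-ene fragmentation that limits alkyl ynol ethers at these temperatures is not available, and the final KOH–MeOH treatment cleaves any ester formed between 22 and the ketene.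

**Step 11**
Reactants: 22 ring C phenol
Product: 23 C6 trifluoromethanesulfonate of 22
Conditions: Tf2O, pyridine, CH2Cl2, −20 → 0 °C
Reagents that add atoms: trifluoromethanesulfonic anhydride, O=S(=O)(OS(=O)(=O)C(F)(F)F)C(F)(F)F
Why: Sulfonylation of the C6 phenol, which has only one ortho substituent, turns the extra oxygen into a group that zerovalent palladium can insert into, and the MOM acetal survives the pyridine-buffered medium.

**Step 12**
Reactants: 23 C6 trifluoromethanesulfonate
Product: 24 1-[2-(4-chlorophenyl)ethyl]-3,4-dimethoxy-2-{2-[2-(3,4-dimethoxy-5-(methoxymethoxy)phenyl)ethyl]phenoxy}benzene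
Conditions: Pd(OAc)2 (cat.), 1,1'-bis(diphenylphosphino)ferrocene, HCO2H, Et3N, DMF, 80 °C
Reagents that add atoms: none
Why: Palladium-catalysed formate reduction of an aryl triflate (oxidative addition, formate exchange, loss of CO2, C–H reductive elimination); with a diarylphosphine ligand at this temperature the unactivated ring B chloride does not undergo oxidative addition.

**Step 13**
Reactants: 24 MOM ether
Product: 25 5-{2-[2-(6-(2-(4-chlorophenyl)ethyl)-2,3-dimethoxyphenoxy)phenyl]ethyl}-2,3-dimethoxyphenol
Conditions: HCl (aq.), MeOH–THF, 50 °C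
Reagents that add atoms: none
Why: Acid-catalysed acetal exchange with methanol removes the MOM group and leaves the methyl ethers, the diaryl ether and the aryl chloride untouched.

**Step 14**
Reactants: 25 seco-phenol
Product: 26 tetra-O-methyl ether of the target macrocycle
Conditions: Pd(OAc)2, 2-di-tert-butylphosphino-2',4',6'-triisopropylbiphenyl, K3PO4, toluene, 100 °C, high dilution (slow addition)
Reagents that add atoms: none
Why: Intramolecular palladium-catalysed C–O coupling of a phenol with an aryl chloride (Buchwald–Hartwig-type etherification, the bulky biarylphosphine promoting C–O reductive elimination) closes the 17-membered ring at an unhindered para position, with dilution favouring cyclisation over oligomerisation.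

**Step 15**
Reactants: 26 tetra-O-methyl ether
Product: 27 target CNP0114693.0
Conditions: BBr3 (excess), CH2Cl2, −78 °C → rt; then H2O
Reagents that add atoms: none
Why: Lewis acid demethylation, in which bromide attacks the four O-methyl carbons of the BBr3 adducts and frees both catechols, while the diaryl ether oxygens carry no sp3 carbon and stay intact.

**Compound list**
1 | 3-hydroxy-4,5-dimethoxybenzaldehyde | O=Cc1cc(O)c(OC)c(OC)c1 | starting material
2 | 3,4-dimethoxy-5-(methoxymethoxy)benzaldehyde | O=Cc1cc(OCOC)c(OC)c(OC)c1 | intermediate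
3 | (2-hydroxybenzyl)triphenylphosphonium bromide | Oc1ccccc1C[P+](c1ccccc1)(c1ccccc1)c1ccccc1.[Br-] | starting material
4 | potassium 2-[(triphenylphosphoranylidene)methyl]phenolate (not isolated) | [K+].[O-]c1ccccc1C=P(c1ccccc1)(c1ccccc1)c1ccccc1 | intermediate
5 | 2-[2-(3,4-dimethoxy-5-(methoxymethoxy)phenyl)ethenyl]phenol, E/Z mixture, geometry not defined | Oc1ccccc1C=Cc1cc(OCOC)c(OC)c(OC)c1 | intermediate
6 | 2-[2-(3,4-dimethoxy-5-(methoxymethoxy)phenyl)ethyl]phenol | Oc1ccccc1CCc1cc(OCOC)c(OC)c(OC)c1 | intermediate
7 | trichloroethylene | ClC=C(Cl)Cl | starting material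
8 | 1-{[(E)-1,2-dichloroethenyl]oxy}-2-[2-(3,4-dimethoxy-5-(methoxymethoxy)phenyl)ethyl]benzene | Cl/C=C(/Cl)Oc1ccccc1CCc1cc(OCOC)c(OC)c(OC)c1 | intermediate
9 | 2-(4-chlorophenyl)ethanol | OCCc1ccc(Cl)cc1 | starting material
10 | 2-(4-chlorophenyl)ethyl trifluoromethanesulfonate | O=S(=O)(OCCc1ccc(Cl)cc1)C(F)(F)F | intermediate
11 | 1-[(chloroethynyl)oxy]-2-[2-(3,4-dimethoxy-5-(methoxymethoxy)phenyl)ethyl]benzene (not isolated) | ClC#COc1ccccc1CCc1cc(OCOC)c(OC)c(OC)c1 | intermediate
12 | lithium aryloxyacetylide of 11 (not isolated) | [Li]C#COc1ccccc1CCc1cc(OCOC)c(OC)c(OC)c1 | intermediate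
13 | 1-{[4-(4-chlorophenyl)but-1-yn-1-yl]oxy}-2-[2-(3,4-dimethoxy-5-(methoxymethoxy)phenyl)ethyl]benzene | COCOc1cc(CCc2ccccc2OC#CCCc2ccc(Cl)cc2)cc(OC)c1OC | intermediate
14 | dimethyl squarate (3,4-dimethoxycyclobut-3-ene-1,2-dione) | COC1=C(OC)C(=O)C1=O | starting material
15 | 4-hydroxy-2,3-dimethoxycyclobut-2-en-1-one, racemic | COC1=C(OC)C(O)C1=O | intermediate
16 | 4-acetoxy-2,3-dimethoxycyclobut-2-en-1-one, racemic | COC1=C(OC)C(OC(C)=O)C1=O | intermediate
17 | 2,3-dimethoxycyclobut-2-en-1-one | COC1=C(OC)C(=O)C1 | intermediate
18 | 2,3-dimethoxybuta-1,3-dien-1-one (dimethoxyvinylketene, not isolated) | C=C(OC)C(OC)=C=O | intermediate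
19 | 2-[2-(4-chlorophenyl)ethyl]-4-methoxy-4-(1-methoxyethenyl)-3-aryloxycyclobut-2-en-1-one, racemic (not isolated) | O=C1C(CCc2ccc(Cl)cc2)=C(Oc2ccccc2CCc2cc(OCOC)c(OC)c(OC)c2)C1(OC)C(OC)=C | intermediate
20 | (Z)-dienylketene from ring opening of 19 (not isolated) | O=C=C(CCc1ccc(Cl)cc1)/C(Oc1ccccc1CCc1cc(OCOC)c(OC)c(OC)c1)=C(OC)\C(OC)=C | intermediate
21 | cyclohexa-2,4-dienone tautomer of 22 (not isolated) | O=C1CC(OC)=C(OC)C(Oc2ccccc2CCc2cc(OCOC)c(OC)c(OC)c2)=C1CCc1ccc(Cl)cc1 | intermediate
22 | 2-[2-(4-chlorophenyl)ethyl]-4,5-dimethoxy-3-{2-[2-(3,4-dimethoxy-5-(methoxymethoxy)phenyl)ethyl]phenoxy}phenol | Oc1cc(OC)c(OC)c(Oc2ccccc2CCc2cc(OC)c(OC)c(OCOC)c2)c1CCc1ccc(Cl)cc1 | intermediate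
23 | trifluoromethanesulfonate of 22 at the C6 oxygen | O=S(=O)(Oc1cc(OC)c(OC)c(Oc2ccccc2CCc2cc(OC)c(OC)c(OCOC)c2)c1CCc1ccc(Cl)cc1)C(F)(F)F | intermediate
24 | 1-[2-(4-chlorophenyl)ethyl]-3,4-dimethoxy-2-{2-[2-(3,4-dimethoxy-5-(methoxymethoxy)phenyl)ethyl]phenoxy}benzene | COCOc1cc(CCc2ccccc2Oc2c(CCc3ccc(Cl)cc3)ccc(OC)c2OC)cc(OC)c1OC | intermediate
25 | 5-{2-[2-(6-(2-(4-chlorophenyl)ethyl)-2,3-dimethoxyphenoxy)phenyl]ethyl}-2,3-dimethoxyphenol | Oc1cc(CCc2ccccc2Oc2c(CCc3ccc(Cl)cc3)ccc(OC)c2OC)cc(OC)c1OC | intermediate
26 | tetra-O-methyl ether of the target (17-membered bis-bibenzyl bis-diaryl ether) | COc1cc2cc(c1OC)Oc1ccc(cc1)CCc1ccc(OC)c(OC)c1Oc1ccccc1CC2 | intermediate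
27 | CNP0114693.0 | Oc1cc2cc(c1O)Oc1ccc(cc1)CCc1ccc(O)c(O)c1Oc1ccccc1CC2 | target

**Step count**
Total: 15 steps. Longest linear sequence: 11 steps (1, 2, 3, 4, 6, 10, 11, 12, 13, 14, 15).

**Steps most likely to fail**

Step 10 (benzannulation). The aryloxy group makes the alkyne a weaker nucleophile than an alkyl ynol ether. Capture of the vinylketene may therefore lose out to its re-closure, its dimerisation or its addition to the product phenol, and reversed orientation in the [2+2] step would give the regioisomeric phenol. The fallback gives up ring construction and makes the C2–O bond by nucleophilic aromatic substitution. It sets out from 6: heating 6 with 2-fluoro-3,4-dimethoxybenzaldehyde and Cs2CO3 in DMA at 130 °C should give 2-{2-[2-(3,4-dimethoxy-5-(methoxymethoxy)phenyl)ethyl]phenoxy}-3,4-dimethoxybenzaldehyde F1, the aldehyde activating the ortho fluoride. Wittig reaction of F1 with the ylide from (4-chlorobenzyl)triphenylphosphonium chloride (KOtBu, THF) gives the chlorostilbene F2. Diimide reduction of F2 (p-toluenesulfonyl hydrazide, NaOAc, THF–H2O, reflux), which spares the aryl chloride, comes back to the route at 24; steps 11 and 12 are then not needed.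

Step 14 (macrocyclisation). At the dilution needed for ring closure the catalyst turns over slowly, so intermolecular coupling to dimers and oligomers and reduction of the C–Cl bond may compete. The fallback closes the same ether by copper-mediated oxidative coupling of a boronic acid. It sets out from 24: Miyaura borylation of the aryl chloride (Pd2(dba)3, 2-dicyclohexylphosphino-2',4',6'-triisopropylbiphenyl, B2pin2, KOAc, dioxane, 110 °C) gives the pinacol boronate F3. Aqueous HCl in MeOH–THF with excess methylboronic acid removes the MOM group and the pinacol to give the phenol boronic acid F4. Chan–Lam coupling of F4 (Cu(OAc)2, Et3N, 4 Å molecular sieves, CH2Cl2, air, high dilution) comes back to the route at 26.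

Step 9 (removal of the acetoxy group). The acetate may ionise with loss of a methyl group to the semisquarate before it is reduced. Protonation at the methoxy-bearing end of the ambident intermediate would give the 3,4-dimethoxy isomer, and the enone may be reduced further. The fallback leaves the oxygen on the four-membered ring and removes it later from the arene, where deoxygenation is routine. It sets out from 15: TBSCl and imidazole in DMF give 4-(tert-butyldimethylsilyloxy)-2,3-dimethoxycyclobut-2-en-1-one F5. Heating F5 with 13 under the conditions of step 10 should give the ring C phenol carrying a silyloxy group at C5, F6. TBAF in THF under argon gives the C5,C6-catechol F7, and Tf2O with pyridine gives the bis-triflate F8. Double reduction of F8 with Pd(OAc)2, 1,1'-bis(diphenylphosphino)ferrocene, HCO2H and Et3N in DMF comes back to the route at 24.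

**Further compounds**
F1 | step 10 | 2-{2-[2-(3,4-dimethoxy-5-(methoxymethoxy)phenyl)ethyl]phenoxy}-3,4-dimethoxybenzaldehyde | O=Cc1ccc(OC)c(OC)c1Oc1ccccc1CCc1cc(OCOC)c(OC)c(OC)c1
F2 | step 10 | 1-[2-(4-chlorophenyl)ethenyl]-3,4-dimethoxy-2-{2-[2-(3,4-dimethoxy-5-(methoxymethoxy)phenyl)ethyl]phenoxy}benzene, E/Z mixture | Clc1ccc(C=Cc2ccc(OC)c(OC)c2Oc2ccccc2CCc2cc(OCOC)c(OC)c(OC)c2)cc1
F3 | step 14 | pinacol boronate of 24 (Bpin in place of Cl) | COCOc1cc(CCc2ccccc2Oc2c(CCc3ccc(B4OC(C)(C)C(C)(C)O4)cc3)ccc(OC)c2OC)cc(OC)c1OC
F4 | step 14 | boronic acid analogue of 25 (B(OH)2 in place of Cl) | Oc1cc(CCc2ccccc2Oc2c(CCc3ccc(B(O)O)cc3)ccc(OC)c2OC)cc(OC)c1OC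
F5 | step 9 | 4-(tert-butyldimethylsilyloxy)-2,3-dimethoxycyclobut-2-en-1-one, racemic | COC1=C(OC)C(O[Si](C)(C)C(C)(C)C)C1=O
F6 | step 9 | analogue of 22 with a tert-butyldimethylsilyloxy group at C5 of ring C | CC(C)(C)[Si](C)(C)Oc1c(O)c(CCc2ccc(Cl)cc2)c(Oc2ccccc2CCc2cc(OCOC)c(OC)c(OC)c2)c(OC)c1OC
F7 | step 9 | C5,C6-catechol of ring C | Oc1c(O)c(CCc2ccc(Cl)cc2)c(Oc2ccccc2CCc2cc(OCOC)c(OC)c(OC)c2)c(OC)c1OC
F8 | step 9 | C5,C6-bis(trifluoromethanesulfonate) of F7 | O=S(=O)(Oc1c(OS(=O)(=O)C(F)(F)F)c(CCc2ccc(Cl)cc2)c(Oc2ccccc2CCc2cc(OCOC)c(OC)c(OC)c2)c(OC)c1OC)C(F)(F)F
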